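The route rests on disconnecting the cyclohexenone ring (C4a, C5, C6, C7, C8, C8a) across C7–C8 and C4a–C8a. This ring has its C6 carbonyl para to C8a and its C8 orsellinate trans to the C8a–C1 branch, the pattern delivered by a 2-silyloxydiene and an (E)-3-acyloxyacrolein. One catalytic enantioselective Diels–Alder reaction therefore unites an open-chain silyloxy trienyne (C7 methyl to propenyl) with an acrolein already carrying the protected orsellinate, closing the carbocycle and fixing C8 and C8a with all carbons in place. Dehydrogenation, C7 hydroxylation and desilylation follow; the pyran ring (O2, C1, C8a, C4a, C4, C3) is closed last by 6-endo-dig addition of the C1 hydroxyl to the alkyne.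

Key step: step 8

Remark: atoms carry the isochromene locants of the target (C1, O2, C3, C4, C4a, C5, C6, C7, C8, C8a) in all intermediates; the target is (7R,8S,8aS), with the C7 hydroxyl trans to the C8 ester and the C8 ester trans to the C8a–C1 bond.
Assumption: the (S)-configured oxazaborolidinium ion is taken to leave the Cα Re face of the s-trans enal 12 open, which is the face required here; if the sense proves opposite, the (R)-catalyst is used with no other change.
Assumption: sodium malonaldehyde enolate is bought as the sodium salt and dried before use.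

Step 1
Reactants: 1 (E)-pent-2-en-4-yn-1-ol; 2 (E)-1-bromoprop-1-ene
Product: 3 (2E,6E)-octa-2,6-dien-4-yn-1-ol
Conditions: Pd(PPh3)2Cl2 (2 mol%), CuI (4 mol%), Et3N, THF, 0 °C to rt, excess 2
Reagents that add atoms: none
Why: Sonogashira coupling of a terminal alkyne with an alkenyl bromide tolerates the free allylic alcohol and retains the E geometry of both alkenes.

Step 2
Reactants: 3 (2E,6E)-octa-2,6-dien-4-yn-1-ol
Product: 4 (2E,6E)-octa-2,6-dien-4-ynal
Conditions: activated MnO2, CH2Cl2, rt
Reagents that add atoms: none
Why: MnO2 oxidizes the allylic alcohol selectively to the conjugated aldehyde under neutral conditions that leave the dienyne and its geometry untouched.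

Step 3
Reactants: 4 (2E,6E)-octa-2,6-dien-4-ynal
Product: 5 racemic (4E,8E)-deca-4,8-dien-6-yn-3-ol
Conditions: EtMgBr, THF, −78 °C; aq. NH4Cl
Reagents that add atoms: ethylmagnesium bromide CC[Mg]Br
Why: Grignard 1,2-addition to the unhindered conjugated aldehyde at low temperature gives the secondary allylic alcohol, whose stereocentre is irrelevant because it is oxidized in the next step.

Step 4
Reactants: 5 racemic (4E,8E)-deca-4,8-dien-6-yn-3-ol
Product: 6 (4E,8E)-deca-4,8-dien-6-yn-3-one
Conditions: activated MnO2, CH2Cl2, rt
Reagents that add atoms: none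
Why: MnO2 oxidation of a secondary allylic alcohol gives the ethyl ketone without base or acid, so the conjugated enyne survives.

Step 5
Reactants: 6 (4E,8E)-deca-4,8-dien-6-yn-3-one
Product: 7 (2Z,4E,8E)-3-(tert-butyldimethylsilyloxy)deca-2,4,8-trien-6-yne (the diene)
Conditions: TBSOTf, Et3N, CH2Cl2, −78 to 0 °C; used promptly
Reagents that add atoms: tert-butyldimethylsilyl trifluoromethanesulfonate CC(C)(C)[Si](C)(C)OS(=O)(=O)C(F)(F)F
Why: Soft enolization of an ethyl ketone with a silyl triflate and Et3N gives the silyl enol ether with the usual preference for the Z isomer, which places the future C7 methyl on the outside of the s-cis diene.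

Step 6
Reactants: 8 orsellinic acid (2,4-dihydroxy-6-methylbenzoic acid)
Product: 9 tert-butyldimethylsilyl 2,4-bis(tert-butyldimethylsilyloxy)-6-methylbenzoate
Conditions: TBSCl (3.5 equiv), imidazole, DMF, rt
Reagents that add atoms: tert-butyldimethylsilyl chloride CC(C)(C)[Si](C)(C)Cl
Why: Exhaustive silylation at room temperature caps both phenols and the acid without decarboxylation, and the silyl ester serves as a latent acid chloride.

Step 7
Reactants: 9 tert-butyldimethylsilyl 2,4-bis(tert-butyldimethylsilyloxy)-6-methylbenzoate; 10 sodium malonaldehyde enolate (sodium (E)-3-oxoprop-1-en-1-olate)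
Product: 12 (E)-3-oxoprop-1-enyl 2,4-bis(tert-butyldimethylsilyloxy)-6-methylbenzoate (the dienophile), via acid chloride 11 (not isolated)
Conditions: (COCl)2, DMF (cat.), CH2Cl2, 0 °C to rt; evaporate; then 10, 15-crown-5 (cat.), THF/MeCN, 0 °C to rt
Reagents that add atoms: none
Why: Oxalyl chloride with catalytic DMF converts a silyl ester directly into the acid chloride under neutral conditions, and O-acylation of the malonaldehyde enolate gives the 3-acyloxyacrolein with the trans geometry of the enolate retained.

Step 8
Reactants: 7 (2Z,4E,8E)-3-(tert-butyldimethylsilyloxy)deca-2,4,8-trien-6-yne; 12 (E)-3-oxoprop-1-enyl 2,4-bis(tert-butyldimethylsilyloxy)-6-methylbenzoate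
Product: 13 Diels–Alder adduct: cyclohex-5-ene with the C5=C6 silyl enol ether (6-OTBS), 8a-formyl, 8-aroyloxy trans to the formyl group, and 4a-[(E)-pent-3-en-1-ynyl] and 7-methyl both cis to the formyl group (endo adduct); C8 and C8a configured as in the target; used crude
Conditions: (S)-3,3-diphenyl-1-(o-tolyl)tetrahydro-1H,3H-pyrrolo[1,2-c][1,3,2]oxazaborole (20 mol%) premixed with Tf2NH (18 mol%), CH2Cl2, −78 to −40 °C; Et3N quench, cold filtration
Reagents that add atoms: none
Why: The oxazaborolidinium ion binds the formyl oxygen of 12 and lowers its LUMO, and the diene then adds in a concerted asynchronous [4+2] cycloaddition in which C7, the enol ether carbon with the largest HOMO coefficient, bonds to the enal β carbon (C8) ahead of C4a bonding to the α carbon (C8a). The closest known reaction type is the oxazaborolidinium-catalysed enantioselective Diels–Alder reaction of 2-silyloxy-1,3-dienes with α,β-unsaturated aldehydes, and 3-acyloxyacroleins are known dienophiles. The carbocycle (C4a, C5, C6, C7, C8, C8a) is the only ring closed, by intermolecular suprafacial [4+2] cycloaddition. C8 and C8a are trans because the E geometry of 12 is transferred stereospecifically, and their absolute configuration is set by the catalyst, which screens one face of the s-trans enal so that the diene adds to the Cα Re face; C4a and C7 follow from endo approach of the formyl group and the outward alkynyl and methyl groups, and both are made trigonal later, so an exo adduct converges. The step needs para regiochemistry (C6 silyloxy to C8a formyl) and enal face selectivity: the first is secured by the 2-silyloxy group reinforced by the alkynyl substituent on C4a, the second by the catalyst. The diene reaches the reactive s-cis form readily because both terminal substituents point outward.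

Step 9
Reactants: 13 Diels–Alder adduct (crude)
Product: 14 primary alcohol: as 13 with the 8a-formyl group reduced to CH2OH (C1)
Conditions: NaBH4, MeOH/CH2Cl2, −78 to −40 °C; pH 7 buffer
Reagents that add atoms: none
Why: NaBH4 reduces the aldehyde chemoselectively at low temperature, removing the elimination-prone β-aroyloxy aldehyde, while the doubly ortho-substituted aroate resists both reduction and 1,3-acyl migration.

Step 10
Reactants: 14 primary alcohol
Product: 15 C1 triethylsilyl ether of 14
Conditions: TESCl, imidazole, CH2Cl2, 0 °C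
Reagents that add atoms: chlorotriethylsilane CC[Si](CC)(CC)Cl
Why: Standard silylation of the primary alcohol blocks premature addition of the C1 oxygen to the ynenone that is unveiled in the next step.

Step 11
Reactants: 15 C1 triethylsilyl ether
Product: 16 enynone: cyclohex-4a(5)-en-6-one with 4a-[(E)-pent-3-en-1-ynyl], 7-methyl (trans to the aroate as formed, configuration immaterial), 8-aroyloxy and 8a-CH2OTES (trans to the aroate); used directly
Conditions: Pd(OAc)2 (1.1 equiv), MeCN, rt; filtration through Celite and neutral silica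
Reagents that add atoms: none
Why: In this Saegusa–Ito oxidation the silyl enol ether transmetallates to a C5-bound palladium enolate and syn β-hydride elimination of the only β-hydrogen (C4a–H) gives the C4a=C5 enone regiospecifically under base-free conditions, which matters because enolization of this β-aroyloxy ketone would expel the aroate and aromatize the ring.

Step 12
Reactants: 16 enynone
Product: 19 C7 triethylsilyloxy enynone (7R,8S,8aS in target numbering) carrying the C8 aroate and the C1 triethylsilyl ether, via silyloxydiene 17 (not isolated), via silyloxy epoxide 18 (not isolated)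
Conditions: TESOTf, Et3N, CH2Cl2, −78 °C; pentane work-up; then DMDO (1.05 equiv), acetone/CH2Cl2, −78 to −20 °C, then rt
Reagents that add atoms: triethylsilyl trifluoromethanesulfonate CC[Si](CC)(CC)OS(=O)(=O)C(F)(F)F; dimethyldioxirane CC1(C)OO1
Why: In this Rubottom oxidation kinetic soft enolization toward C7 gives the cross-conjugated 2-silyloxydiene without a free enolate that could expel the aroate, the electron-rich tetrasubstituted enol ether is then epoxidized in preference to the other alkenes on the face anti to the adjacent C8 aroyloxy group, and epoxide opening with 1,4-silyl shift gives the silyloxy ketone with the C7 oxygen trans to the C8 ester, which sets C7.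

Step 13
Reactants: 19 C7 triethylsilyloxy enynone
Product: 20 seco-target hydroxy enynone: (7R,8S,8aS in target numbering) 7-hydroxy-7-methyl-6-oxo-4a-[(E)-pent-3-en-1-ynyl]cyclohex-4a(5)-ene with the free orsellinate at C8 and CH2OH at C8a
Conditions: HF·pyridine, pyridine, THF, 0 °C to rt
Reagents that add atoms: none
Why: Buffered HF removes both triethylsilyl ethers and the two aryl silyl ethers (activated by the ortho and para acyl group) without base, so the hindered aroate and the α-ketol stay in place and no stereocentre is touched.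

Step 14
Reactants: 20 seco-target hydroxy enynone
Product: 21 target, (7R,8S,8aS)-7-hydroxy-7-methyl-6-oxo-3-[(E)-prop-1-en-1-yl]-6,7,8,8a-tetrahydro-1H-isochromen-8-yl 2,4-dihydroxy-6-methylbenzoate
Conditions: Ph3PAuNTf2 (5 mol%), CH2Cl2, 0 °C to rt
Reagents that add atoms: none
Why: In this gold-catalysed intramolecular hydroalkoxylation the monovalent gold cation activates the alkyne and the C1 hydroxyl adds 6-endo-dig at C3, the δ carbon of the C6=O, C5=C4a, C4≡C3 ynenone and therefore the electrophilic alkyne terminus, after which protodeauration gives the pyran ring without touching any stereocentre.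

Compound list
1 | (E)-pent-2-en-4-yn-1-ol | OC/C=C/C#C | starting material
2 | (E)-1-bromoprop-1-ene | C/C=C/Br | starting material
3 | (2E,6E)-octa-2,6-dien-4-yn-1-ol | C/C=C/C#C/C=C/CO | intermediate
4 | (2E,6E)-octa-2,6-dien-4-ynal | C/C=C/C#C/C=C/C=O | intermediate
5 | racemic (4E,8E)-deca-4,8-dien-6-yn-3-ol | CCC(O)/C=C/C#C/C=C/C | intermediate
6 | (4E,8E)-deca-4,8-dien-6-yn-3-one | CCC(=O)/C=C/C#C/C=C/C | intermediate
7 | (2Z,4E,8E)-3-(tert-butyldimethylsilyloxy)deca-2,4,8-trien-6-yne | C/C=C(\O[Si](C)(C)C(C)(C)C)/C=C/C#C/C=C/C | intermediate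
8 | orsellinic acid | Cc1cc(O)cc(O)c1C(=O)O | starting material
9 | tert-butyldimethylsilyl 2,4-bis(tert-butyldimethylsilyloxy)-6-methylbenzoate | Cc1cc(O[Si](C)(C)C(C)(C)C)cc(O[Si](C)(C)C(C)(C)C)c1C(=O)O[Si](C)(C)C(C)(C)C | intermediate
10 | sodium malonaldehyde enolate | [Na+].[O-]/C=C/C=O | starting material
11 | 2,4-bis(tert-butyldimethylsilyloxy)-6-methylbenzoyl chloride | Cc1cc(O[Si](C)(C)C(C)(C)C)cc(O[Si](C)(C)C(C)(C)C)c1C(=O)Cl | intermediate
12 | (E)-3-oxoprop-1-enyl 2,4-bis(tert-butyldimethylsilyloxy)-6-methylbenzoate | O=C/C=C/OC(=O)c1c(C)cc(O[Si](C)(C)C(C)(C)C)cc1O[Si](C)(C)C(C)(C)C | intermediate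
13 | Diels–Alder adduct (endo; 8-aroyloxy trans to 8a-formyl, 4a-alkynyl and 7-methyl cis to formyl) | C/C=C/C#C[C@@H]1C=C(O[Si](C)(C)C(C)(C)C)[C@H](C)[C@@H](OC(=O)c2c(C)cc(O[Si](C)(C)C(C)(C)C)cc2O[Si](C)(C)C(C)(C)C)[C@@H]1C=O | intermediate
14 | primary alcohol from 13 | C/C=C/C#C[C@@H]1C=C(O[Si](C)(C)C(C)(C)C)[C@H](C)[C@@H](OC(=O)c2c(C)cc(O[Si](C)(C)C(C)(C)C)cc2O[Si](C)(C)C(C)(C)C)[C@@H]1CO | intermediate
15 | C1 triethylsilyl ether of 14 | C/C=C/C#C[C@@H]1C=C(O[Si](C)(C)C(C)(C)C)[C@H](C)[C@@H](OC(=O)c2c(C)cc(O[Si](C)(C)C(C)(C)C)cc2O[Si](C)(C)C(C)(C)C)[C@@H]1CO[Si](CC)(CC)CC | intermediate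
16 | enynone with C1 triethylsilyl ether | C/C=C/C#CC1=CC(=O)[C@H](C)[C@@H](OC(=O)c2c(C)cc(O[Si](C)(C)C(C)(C)C)cc2O[Si](C)(C)C(C)(C)C)[C@@H]1CO[Si](CC)(CC)CC | intermediate
17 | cross-conjugated 6-triethylsilyloxy diene (C6=C7, C4a=C5) | C/C=C/C#CC1=CC(O[Si](CC)(CC)CC)=C(C)[C@@H](OC(=O)c2c(C)cc(O[Si](C)(C)C(C)(C)C)cc2O[Si](C)(C)C(C)(C)C)[C@@H]1CO[Si](CC)(CC)CC | intermediate
18 | C6–C7 silyloxy epoxide, oxygen anti to the C8 aroate | C/C=C/C#CC1=C[C@]2(O[Si](CC)(CC)CC)O[C@]2(C)[C@@H](OC(=O)c3c(C)cc(O[Si](C)(C)C(C)(C)C)cc3O[Si](C)(C)C(C)(C)C)[C@@H]1CO[Si](CC)(CC)CC | intermediate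
19 | C7 triethylsilyloxy enynone (7R,8S,8aS in target numbering) | C/C=C/C#CC1=CC(=O)[C@](C)(O[Si](CC)(CC)CC)[C@@H](OC(=O)c2c(C)cc(O[Si](C)(C)C(C)(C)C)cc2O[Si](C)(C)C(C)(C)C)[C@@H]1CO[Si](CC)(CC)CC | intermediate
20 | seco-target hydroxy enynone (7R,8S,8aS in target numbering) | C/C=C/C#CC1=CC(=O)[C@](C)(O)[C@@H](OC(=O)c2c(C)cc(O)cc2O)[C@@H]1CO | intermediate
21 | CNP0130178.5, (7R,8S,8aS)-7-hydroxy-7-methyl-6-oxo-3-[(E)-prop-1-en-1-yl]-6,7,8,8a-tetrahydro-1H-isochromen-8-yl 2,4-dihydroxy-6-methylbenzoate | C/C=C/C1=CC2=CC(=O)[C@](C)(O)[C@@H](OC(=O)c3c(C)cc(O)cc3O)[C@@H]2CO1 | target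

Total step count: 14. Longest linear sequence: 12 steps (steps 1 to 5, then 8 to 14); the orsellinate branch (steps 6 and 7) joins at step 8.

Steps most likely to fail

Step 8. The strongly acidic boron cation may desilylate the diene or divert it into open-chain Mukaiyama-type addition to the enal. The doubly end-substituted diene may also add too slowly at low temperature, or the enal faces may be discriminated poorly. The fallback sets out from 7 and 12 and replaces asymmetric catalysis by resolution. The cycloaddition is run without a chiral catalyst (toluene, 60 to 80 °C, or ZnBr2 in CH2Cl2 at low temperature) to give the racemic Diels–Alder adduct F1. Immediate NaBH4 reduction gives the racemic primary alcohol F2. Preparative chromatography on a chiral stationary phase then separates the enantiomers and delivers 14, where the route is rejoined.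

Step 12. Oxygen may be delivered to the wrong face of the C6–C7 enol ether, because the C1 silyloxymethyl group lies on the face that the oxidant is meant to use and competes with the C8 aroate as the controlling element. Enolization toward C8a and ionization of the allylic aroate are lesser concerns. The fallback replaces substrate control by reagent control and sets out from silyloxydiene 17, isolated by non-aqueous work-up. A Shi epoxidation with the fructose-derived chiral ketone of the matching enantiomeric series, KHSO5 and K2CO3 buffer in MeCN/dimethoxymethane/water at 0 °C gives the silyloxy epoxide 18. This hydrolyses in the medium to the C7 hydroxy enynone F3, which keeps its other silyl groups. Treatment of F3 with HF·pyridine as in step 13 rejoins the route at 20.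

Step 11. Transmetallation of the bulky silyl enol ether may be slow, divalent palladium may be diverted by the enyne, and the β-aroyloxy ketone may lose its aroate during a prolonged reaction or work-up. The fallback uses selenoxide elimination and sets out from 15. PhSeCl in CH2Cl2 at −78 °C reacts at the nucleophilic C5 of the enol ether, anti to the alkynyl group, to give the α-phenylselanyl ketone F4. Oxidation with NaIO4 in aqueous THF gives the selenoxide F5, which undergoes syn elimination with C4a–H at or below room temperature and returns to the route at 16.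

Further compounds
F1 | step 8 | racemic Diels–Alder adduct (13 and its mirror image) | C/C=C/C#C[C@@H]1C=C(O[Si](C)(C)C(C)(C)C)[C@H](C)[C@@H](OC(=O)c2c(C)cc(O[Si](C)(C)C(C)(C)C)cc2O[Si](C)(C)C(C)(C)C)[C@@H]1C=O.C/C=C/C#C[C@H]1C=C(O[Si](C)(C)C(C)(C)C)[C@@H](C)[C@H](OC(=O)c2c(C)cc(O[Si](C)(C)C(C)(C)C)cc2O[Si](C)(C)C(C)(C)C)[C@H]1C=O
F2 | step 8 | racemic primary alcohol (14 and its mirror image) | C/C=C/C#C[C@@H]1C=C(O[Si](C)(C)C(C)(C)C)[C@H](C)[C@@H](OC(=O)c2c(C)cc(O[Si](C)(C)C(C)(C)C)cc2O[Si](C)(C)C(C)(C)C)[C@@H]1CO.C/C=C/C#C[C@H]1C=C(O[Si](C)(C)C(C)(C)C)[C@@H](C)[C@H](OC(=O)c2c(C)cc(O[Si](C)(C)C(C)(C)C)cc2O[Si](C)(C)C(C)(C)C)[C@H]1CO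
F3 | step 12 | C7 hydroxy enynone with aryl silyl ethers and C1 triethylsilyl ether intact | C/C=C/C#CC1=CC(=O)[C@](C)(O)[C@@H](OC(=O)c2c(C)cc(O[Si](C)(C)C(C)(C)C)cc2O[Si](C)(C)C(C)(C)C)[C@@H]1CO[Si](CC)(CC)CC
F4 | step 11 | C5 phenylselanyl ketone (selenium trans to the C4a alkynyl group) | C/C=C/C#C[C@@H]1[C@@H]([Se]c2ccccc2)C(=O)[C@H](C)[C@@H](OC(=O)c3c(C)cc(O[Si](C)(C)C(C)(C)C)cc3O[Si](C)(C)C(C)(C)C)[C@@H]1CO[Si](CC)(CC)CC
F5 | step 11 | C5 phenylseleninyl ketone (selenoxide of F4) | C/C=C/C#C[C@@H]1[C@@H]([Se](=O)c2ccccc2)C(=O)[C@H](C)[C@@H](OC(=O)c3c(C)cc(O[Si](C)(C)C(C)(C)C)cc3O[Si](C)(C)C(C)(C)C)[C@@H]1CO[Si](CC)(CC)CC
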